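**Retrosynthetic overview**

1. The hydroperoxide is introduced last by a Schenck ene reaction of a prenyl ketone side chain. That chain comes from an α‑methylene aldehyde (masked as a diethyl acetal until late) by allylation, cross‑metathesis and oxidation; the tiglate is put on by acylation.
2. The cis‑epoxy ketone comes from a 2‑methyl‑3‑silylcyclohex‑2‑enone by 1,2‑reduction, hydroxyl‑directed epoxidation, re‑oxidation and fluoride removal of both silyl groups.
3. Key disconnection: the cyclohexenone is opened at two ring bonds, carbonyl carbon to the methyl‑bearing carbon and ring CH2 to the neighbouring sp2 carbon. This gives a trans‑2‑siloxy‑3‑alkenylcyclobutanone and 1‑(trimethylsilyl)propyne, joined by nickel‑catalysed alkyne insertion into the acyl–CH2 bond. The enabling feature is the strained four‑membered ketone ring: its carbonyl carbon and its unsubstituted α‑CH2 carbon are the two atoms whose bond is cut, while the two ring stereocentres (C–OSiEt3 and C–side chain) are untouched.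
4. The cyclobutanone comes from a prochiral 3‑alkenylcyclobutanone by enantioselective deprotonation and Rubottom oxidation. That ketone comes from commercial 3‑oxocyclobutanecarboxylic acid and 2‑bromoacrolein diethyl acetal by decarboxylative alkenylation.
5. Ring order: the four‑membered ring is purchased; the six‑membered carbocycle is formed in step 4; the oxirane is formed in step 6.

Key step: step 4

Atom numbers in the text are those of cyclohexenone 9: C1 = C=O, C2 = C–CH3, C3, C4 = CH2, C5 = carbon bearing the side chain, C6 = C–O.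

The enantiomer of the lithium amide that gives the (3R)‑enol ether is used in step 2; both enantiomers of the amine are equally available.

**Route**

Step 1
Reactants: 1 3-oxocyclobutane-1-carboxylic acid; 2 2-bromo-3,3-diethoxyprop-1-ene
Product: 3 3-(3,3-diethoxyprop-1-en-2-yl)cyclobutan-1-one
Conditions: Ir[dF(CF3)ppy]2(dtbbpy)PF6 (1 mol %), NiCl2·glyme (5 mol %), dtbbpy (5 mol %), Cs2CO3, DMSO, blue LEDs, rt
Reagents that add atoms: none
Why: Metallaphotoredox decarboxylative alkenylation, in which the carboxylate is oxidised by the excited iridium photocatalyst, loses CO2, and the secondary 3-oxocyclobutyl radical is captured by the alkenylnickel species formed from 2 before C(sp3)–C(sp2) reductive elimination; the product is achiral.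

Step 2
Reactants: 3 3-(3,3-diethoxyprop-1-en-2-yl)cyclobutan-1-one
Product: 5 triethyl{[(3R)-3-(3,3-diethoxyprop-1-en-2-yl)cyclobut-1-en-1-yl]oxy}silane, via lithium enolate 4 (not isolated)
Conditions: C2-symmetric lithium bis(1-phenylethyl)amide (enantiomer as required for 5, from the amine and n-BuLi), Et3SiCl present during deprotonation, THF, −100 °C
Reagents that add atoms: chlorotriethylsilane CC[Si](Cl)(CC)CC
Why: Desymmetrising enolisation of a prochiral 3-substituted cyclobutanone by a C2-symmetric chiral lithium amide with in situ silyl trapping; the base distinguishes the two enantiotopic α-CH2 groups and thereby fixes the ring stereocentre as R.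

Step 3
Reactants: 5 triethyl{[(3R)-3-(3,3-diethoxyprop-1-en-2-yl)cyclobut-1-en-1-yl]oxy}silane
Product: 7 (2S,3S)-3-(3,3-diethoxyprop-1-en-2-yl)-2-[(triethylsilyl)oxy]cyclobutan-1-one, via siloxy oxirane 6 (not isolated)
Conditions: DMDO, acetone/CH2Cl2, −78 °C → rt
Reagents that add atoms: dimethyldioxirane CC1(C)OO1
Why: Rubottom oxidation, in which the dioxirane epoxidises the electron-rich enol ether on the cyclobutene face opposite the neighbouring side chain and the siloxy oxirane opens with 1,4-silyl shift to the α-siloxy ketone, so the new C–O centre is trans to the side chain (also the stable arrangement at this enolisable carbon).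

Step 4
Reactants: 7 (2S,3S)-3-(3,3-diethoxyprop-1-en-2-yl)-2-[(triethylsilyl)oxy]cyclobutan-1-one; 8 trimethyl(prop-1-yn-1-yl)silane
Product: 9 (5S,6S)-5-(3,3-diethoxyprop-1-en-2-yl)-2-methyl-6-[(triethylsilyl)oxy]-3-(trimethylsilyl)cyclohex-2-en-1-one
Conditions: Ni(cod)2 (10 mol %), PCy3 (20 mol %), toluene, 90 °C
Reagents that add atoms: none
Why: Zerovalent nickel couples the strained ring carbonyl of 7 with alkyne 8 by oxidative cyclisation to a catalyst-bound spiro oxanickelacyclopentene, in which the bond from the carbonyl carbon to the methyl-bearing alkyne carbon is made; β-carbon elimination of the ring CH2 then opens the four-membered ring to a catalyst-bound seven-membered nickelacycle, and C(sp3)–C(sp2) reductive elimination joins that CH2 to the silyl-bearing carbon. The closest known reaction type is the nickel-catalysed intermolecular insertion of internal alkynes into cyclobutanones and into 2-substituted 3-azetidinones, which open at the unsubstituted acyl–CH2 bond with retention of the α-stereocentre. The six-membered ring is closed as a formal [4+2] annulation, that is a two-carbon ring expansion in which the four-carbon unit C1–C6–C5–C4 comes from 7 and the ring-closing event is the reductive elimination. No stereocentre is created: C5 and C6 lie outside the reorganising bonds and are carried over unchanged from C3 and C2 of 7, the trans arrangement also being the stable one at the enolisable C6. Two selectivities are needed: opening of the acyl–CH2 bond and not the acyl–CH(OSiEt3) bond, secured because the unhindered primary carbon migrates to nickel in the β-carbon elimination, and the orientation of the alkyne, secured by the silyl group, which takes the nickel-bound position in the oxidative cyclisation so that methyl ends up next to the carbonyl group and which also suppresses alkyne oligomerisation.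

Step 5
Reactants: 9 (5S,6S)-5-(3,3-diethoxyprop-1-en-2-yl)-2-methyl-6-[(triethylsilyl)oxy]-3-(trimethylsilyl)cyclohex-2-en-1-one
Product: 10 (1S,5S,6S)-5-(3,3-diethoxyprop-1-en-2-yl)-2-methyl-6-[(triethylsilyl)oxy]-3-(trimethylsilyl)cyclohex-2-en-1-ol
Conditions: NaBH4, CeCl3·7H2O, EtOH, −40 °C
Reagents that add atoms: none
Why: Luche reduction gives clean 1,2-reduction of the enone, and axial hydride delivery to the half-chair with both ring substituents equatorial places the new C1 hydroxyl equatorial, trans to the C6 siloxy group and cis to the C5 side chain.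

Step 6
Reactants: 10 (1S,5S,6S)-5-(3,3-diethoxyprop-1-en-2-yl)-2-methyl-6-[(triethylsilyl)oxy]-3-(trimethylsilyl)cyclohex-2-en-1-ol
Product: 11 (1R,2R,3S,4S,6R)-4-(3,3-diethoxyprop-1-en-2-yl)-1-methyl-3-[(triethylsilyl)oxy]-6-(trimethylsilyl)-7-oxabicyclo[4.1.0]heptan-2-ol
Conditions: VO(acac)2 (5 mol %), t-BuOOH, CH2Cl2, 0 °C → rt
Reagents that add atoms: tert-butyl hydroperoxide CC(C)(C)OO
Why: Hydroxyl-directed epoxidation of a cyclic allylic alcohol with a vanadyl catalyst and an alkyl hydroperoxide delivers oxygen to the ring alkene from the face of the C1 hydroxyl, which sets both oxirane carbons on the face of the side chain and leaves the non-directed side-chain alkene untouched.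

Step 7
Reactants: 11 (1R,2R,3S,4S,6R)-4-(3,3-diethoxyprop-1-en-2-yl)-1-methyl-3-[(triethylsilyl)oxy]-6-(trimethylsilyl)-7-oxabicyclo[4.1.0]heptan-2-ol
Product: 12 (1R,3S,4S,6R)-4-(3,3-diethoxyprop-1-en-2-yl)-1-methyl-3-[(triethylsilyl)oxy]-6-(trimethylsilyl)-7-oxabicyclo[4.1.0]heptan-2-one
Conditions: Dess–Martin periodinane, pyridine, CH2Cl2, 0 °C → rt
Reagents that add atoms: none
Why: Dess–Martin oxidation of the secondary epoxy alcohol to the epoxy ketone under buffered conditions that spare the acetal and the silyl ether; no stereocentre is affected.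

Step 8
Reactants: 12 (1R,3S,4S,6R)-4-(3,3-diethoxyprop-1-en-2-yl)-1-methyl-3-[(triethylsilyl)oxy]-6-(trimethylsilyl)-7-oxabicyclo[4.1.0]heptan-2-one
Product: 13 (1S,3S,4S,6S)-4-(3,3-diethoxyprop-1-en-2-yl)-3-hydroxy-1-methyl-7-oxabicyclo[4.1.0]heptan-2-one
Conditions: TBAF, AcOH, THF, 0 °C → rt
Reagents that add atoms: none
Why: Fluoride-induced protodesilylation of an α,β-epoxysilane, a known reaction that proceeds with retention at the oxirane carbon, runs together with cleavage of the triethylsilyl ether, and acetic acid buffers the medium to protect the liberated α-hydroxy ketone.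

Step 9
Reactants: 13 (1S,3S,4S,6S)-4-(3,3-diethoxyprop-1-en-2-yl)-3-hydroxy-1-methyl-7-oxabicyclo[4.1.0]heptan-2-one
Product: 14 (1S,3S,4S,6S)-4-(3,3-diethoxyprop-1-en-2-yl)-1-methyl-2-oxo-7-oxabicyclo[4.1.0]heptan-3-yl (2E)-2-methylbut-2-enoate
Conditions: tigloyl chloride, pyridine, DMAP (cat.), CH2Cl2, 0 °C
Reagents that add atoms: (E)-2-methylbut-2-enoyl chloride C/C=C(\C)C(=O)Cl
Why: DMAP-catalysed acylation of the secondary α-hydroxy ketone with the acid chloride, with pyridine instead of a trialkylamine so that no vinylketene forms and the E-configured acyl group is not deconjugated; the carbinol configuration is retained.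

Step 10
Reactants: 14 (1S,3S,4S,6S)-4-(3,3-diethoxyprop-1-en-2-yl)-1-methyl-2-oxo-7-oxabicyclo[4.1.0]heptan-3-yl (2E)-2-methylbut-2-enoate
Product: 15 (1S,3S,4S,6S)-1-methyl-2-oxo-4-(3-oxoprop-1-en-2-yl)-7-oxabicyclo[4.1.0]heptan-3-yl (2E)-2-methylbut-2-enoate
Conditions: PPTS (cat.), acetone/H2O, 40 °C
Reagents that add atoms: water O
Why: Acid-catalysed acetal hydrolysis is fast for an acrolein-type acetal because the oxocarbenium ion is allylic, while the electron-poor oxirane next to the ketone and the ester tolerate the weak acid.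

Step 11
Reactants: 15 (1S,3S,4S,6S)-1-methyl-2-oxo-4-(3-oxoprop-1-en-2-yl)-7-oxabicyclo[4.1.0]heptan-3-yl (2E)-2-methylbut-2-enoate
Product: 17 (1S,3S,4S,6S)-4-(3-hydroxyhexa-1,5-dien-2-yl)-1-methyl-2-oxo-7-oxabicyclo[4.1.0]heptan-3-yl (2E)-2-methylbut-2-enoate (both epimers at the carbinol carbon), via boronate ester 16 (not isolated)
Conditions: allylB(pin), toluene, rt; aqueous work-up
Reagents that add atoms: allylboronic acid pinacol ester C=CCB1OC(C)(C)C(C)(C)O1
Why: Allylboration through a six-membered chair transition state is selective for the aldehyde, which is far more electrophilic and less hindered than the ring ketone; the new carbinol centre is not controlled and is removed in step 13.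

Step 12
Reactants: 17 (1S,3S,4S,6S)-4-(3-hydroxyhexa-1,5-dien-2-yl)-1-methyl-2-oxo-7-oxabicyclo[4.1.0]heptan-3-yl (2E)-2-methylbut-2-enoate
Product: 18 (1S,3S,4S,6S)-4-(3-hydroxy-6-methylhepta-1,5-dien-2-yl)-1-methyl-2-oxo-7-oxabicyclo[4.1.0]heptan-3-yl (2E)-2-methylbut-2-enoate (both epimers at the carbinol carbon)
Conditions: second-generation Hoveyda–Grubbs catalyst (5 mol %), 2-methyl-2-butene, CH2Cl2, 40 °C
Reagents that add atoms: 2-methyl-2-butene CC=C(C)C
Why: Olefin cross-metathesis of the monosubstituted alkene with excess 2-methyl-2-butene turns allyl into prenyl, while the 1,1-disubstituted alkene and the trisubstituted electron-poor alkene of the substrate do not engage the ruthenium carbene.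

Step 13
Reactants: 18 (1S,3S,4S,6S)-4-(3-hydroxy-6-methylhepta-1,5-dien-2-yl)-1-methyl-2-oxo-7-oxabicyclo[4.1.0]heptan-3-yl (2E)-2-methylbut-2-enoate
Product: 19 (1S,3S,4S,6S)-1-methyl-4-(6-methyl-3-oxohepta-1,5-dien-2-yl)-2-oxo-7-oxabicyclo[4.1.0]heptan-3-yl (2E)-2-methylbut-2-enoate
Conditions: Dess–Martin periodinane, pyridine, CH2Cl2, 0 °C
Reagents that add atoms: none
Why: Dess–Martin oxidation of the allylic alcohol under buffered conditions should give the β,γ-unsaturated ketone without migration of the prenyl double bond into conjugation, and it merges both carbinol epimers into one compound that is used without delay.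

Step 14
Reactants: 19 (1S,3S,4S,6S)-1-methyl-4-(6-methyl-3-oxohepta-1,5-dien-2-yl)-2-oxo-7-oxabicyclo[4.1.0]heptan-3-yl (2E)-2-methylbut-2-enoate
Product: 20 (1S,3S,4S,6S)-4-[(4E)-6-hydroperoxy-6-methyl-3-oxohepta-1,4-dien-2-yl]-1-methyl-2-oxo-7-oxabicyclo[4.1.0]heptan-3-yl (2E)-2-methylbut-2-enoate
Conditions: O2, tetraphenylporphyrin (cat.), visible light, CH2Cl2, −20 °C
Reagents that add atoms: oxygen O=O
Why: Schenck ene reaction of singlet oxygen with the only electron-rich alkene, in which, as in other β,γ-unsaturated ketones, the hydrogen is taken from the activated CH2 between ketone and alkene, oxygen adds at the tertiary carbon and the double bond moves into conjugation as the E isomer, while the three electron-poor alkenes are inert to the electrophilic oxidant.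

**Compound list**

1 | 3-oxocyclobutane-1-carboxylic acid | O=C1CC(C(=O)O)C1 | starting material
2 | 2-bromo-3,3-diethoxyprop-1-ene (2-bromoacrolein diethyl acetal) | C=C(Br)C(OCC)OCC | starting material
3 | 3-(3,3-diethoxyprop-1-en-2-yl)cyclobutan-1-one | C=C(C(OCC)OCC)C1CC(=O)C1 | intermediate
4 | lithium (3R)-3-(3,3-diethoxyprop-1-en-2-yl)cyclobut-1-en-1-olate | C=C(C(OCC)OCC)[C@@H]1CC(O[Li])=C1 | intermediate (not isolated)
5 | triethyl{[(3R)-3-(3,3-diethoxyprop-1-en-2-yl)cyclobut-1-en-1-yl]oxy}silane | C=C(C(OCC)OCC)[C@@H]1CC(O[Si](CC)(CC)CC)=C1 | intermediate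
6 | (1S,3S,4S)-3-(3,3-diethoxyprop-1-en-2-yl)-1-[(triethylsilyl)oxy]-5-oxabicyclo[2.1.0]pentane (oxirane oxygen trans to the side chain) | C=C(C(OCC)OCC)[C@@H]1C[C@@]2(O[Si](CC)(CC)CC)O[C@@H]12 | intermediate (not isolated)
7 | (2S,3S)-3-(3,3-diethoxyprop-1-en-2-yl)-2-[(triethylsilyl)oxy]cyclobutan-1-one | C=C(C(OCC)OCC)[C@@H]1CC(=O)[C@H]1O[Si](CC)(CC)CC | intermediate
8 | trimethyl(prop-1-yn-1-yl)silane | CC#C[Si](C)(C)C | starting material
9 | (5S,6S)-5-(3,3-diethoxyprop-1-en-2-yl)-2-methyl-6-[(triethylsilyl)oxy]-3-(trimethylsilyl)cyclohex-2-en-1-one | C=C(C(OCC)OCC)[C@@H]1CC([Si](C)(C)C)=C(C)C(=O)[C@H]1O[Si](CC)(CC)CC | intermediate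
10 | (1S,5S,6S)-5-(3,3-diethoxyprop-1-en-2-yl)-2-methyl-6-[(triethylsilyl)oxy]-3-(trimethylsilyl)cyclohex-2-en-1-ol | C=C(C(OCC)OCC)[C@@H]1CC([Si](C)(C)C)=C(C)[C@H](O)[C@H]1O[Si](CC)(CC)CC | intermediate
11 | (1R,2R,3S,4S,6R)-4-(3,3-diethoxyprop-1-en-2-yl)-1-methyl-3-[(triethylsilyl)oxy]-6-(trimethylsilyl)-7-oxabicyclo[4.1.0]heptan-2-ol | C=C(C(OCC)OCC)[C@@H]1C[C@]2([Si](C)(C)C)O[C@]2(C)[C@H](O)[C@H]1O[Si](CC)(CC)CC | intermediate
12 | (1R,3S,4S,6R)-4-(3,3-diethoxyprop-1-en-2-yl)-1-methyl-3-[(triethylsilyl)oxy]-6-(trimethylsilyl)-7-oxabicyclo[4.1.0]heptan-2-one | C=C(C(OCC)OCC)[C@@H]1C[C@]2([Si](C)(C)C)O[C@]2(C)C(=O)[C@H]1O[Si](CC)(CC)CC | intermediate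
13 | (1S,3S,4S,6S)-4-(3,3-diethoxyprop-1-en-2-yl)-3-hydroxy-1-methyl-7-oxabicyclo[4.1.0]heptan-2-one | C=C(C(OCC)OCC)[C@@H]1C[C@@H]2O[C@]2(C)C(=O)[C@H]1O | intermediate
14 | (1S,3S,4S,6S)-4-(3,3-diethoxyprop-1-en-2-yl)-1-methyl-2-oxo-7-oxabicyclo[4.1.0]heptan-3-yl (2E)-2-methylbut-2-enoate | C=C(C(OCC)OCC)[C@@H]1C[C@@H]2O[C@]2(C)C(=O)[C@H]1OC(=O)/C(C)=C/C | intermediate
15 | (1S,3S,4S,6S)-1-methyl-2-oxo-4-(3-oxoprop-1-en-2-yl)-7-oxabicyclo[4.1.0]heptan-3-yl (2E)-2-methylbut-2-enoate | C=C(C=O)[C@@H]1C[C@@H]2O[C@]2(C)C(=O)[C@H]1OC(=O)/C(C)=C/C | intermediate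
16 | O-(4,4,5,5-tetramethyl-1,3,2-dioxaborolan-2-yl) ether of 17 (both epimers at the carbinol carbon) | C=C(C(OB1OC(C)(C)C(C)(C)O1)CC=C)[C@@H]1C[C@@H]2O[C@]2(C)C(=O)[C@H]1OC(=O)/C(C)=C/C | intermediate (not isolated)
17 | (1S,3S,4S,6S)-4-(3-hydroxyhexa-1,5-dien-2-yl)-1-methyl-2-oxo-7-oxabicyclo[4.1.0]heptan-3-yl (2E)-2-methylbut-2-enoate (both epimers at the carbinol carbon) | C=C(C(O)CC=C)[C@@H]1C[C@@H]2O[C@]2(C)C(=O)[C@H]1OC(=O)/C(C)=C/C | intermediate
18 | (1S,3S,4S,6S)-4-(3-hydroxy-6-methylhepta-1,5-dien-2-yl)-1-methyl-2-oxo-7-oxabicyclo[4.1.0]heptan-3-yl (2E)-2-methylbut-2-enoate (both epimers at the carbinol carbon) | C=C(C(O)CC=C(C)C)[C@@H]1C[C@@H]2O[C@]2(C)C(=O)[C@H]1OC(=O)/C(C)=C/C | intermediate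
19 | (1S,3S,4S,6S)-1-methyl-4-(6-methyl-3-oxohepta-1,5-dien-2-yl)-2-oxo-7-oxabicyclo[4.1.0]heptan-3-yl (2E)-2-methylbut-2-enoate | C=C(C(=O)CC=C(C)C)[C@@H]1C[C@@H]2O[C@]2(C)C(=O)[C@H]1OC(=O)/C(C)=C/C | intermediate
20 | (1S,3S,4S,6S)-4-[(4E)-6-hydroperoxy-6-methyl-3-oxohepta-1,4-dien-2-yl]-1-methyl-2-oxo-7-oxabicyclo[4.1.0]heptan-3-yl (2E)-2-methylbut-2-enoate (CNP0284595.1) | C=C(C(=O)/C=C/C(C)(C)OO)[C@@H]1C[C@@H]2O[C@]2(C)C(=O)[C@H]1OC(=O)/C(C)=C/C | target

**Totals**

Total step count: 14. Longest linear sequence: 14 steps (1 → 20).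

**Steps most likely to fail**

Step 4. What may go wrong: β-carbon elimination of the siloxy-bearing α-carbon (the wrong ring bond opens), β-hydride elimination from the alkylnickel intermediate, or slow oxidative cyclisation at the hindered α-siloxy carbonyl group. Fallback: the ring expansion is moved in front of the oxygenation, and the absolute configuration is then set on the six-membered ring. The fallback sets out from 3, whose two acyl–CH2 bonds are identical, so there is no choice of bond. Compound 3 and alkyne 8 under the nickel conditions of step 4 should give the racemic enone rac-5-(3,3-diethoxyprop-1-en-2-yl)-2-methyl-3-(trimethylsilyl)cyclohex-2-en-1-one F1. Kinetic resolution by enantiomer-selective deprotonation at C6 with C2-symmetric lithium bis(1-phenylethyl)amide (the enantiomer that delivers F2), with Et3SiCl present, should convert the matched (5S) enantiomer into the lithium cross-conjugated dienolate F2. This is silylated in the flask to the triethylsilyl dienol ether F3; the (5R)-enone is left behind and separated. Rubottom oxidation of F3 with DMDO, through the siloxy oxirane F4 formed on the face opposite the C5 substituent and its 1,4-silyl shift, comes back to the route at 9.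

Step 8. What may go wrong: base-induced degradation of the α-hydroxy ketone that is set free (α-ketol shift, epimerisation at C6) while the slower cleavage of the carbon–silicon bond is still going on. Fallback: the two desilylations are separated, so that the carbon–silicon bond is cleaved only when no free hydroxyl is left. The fallback sets out from 12. Et3N·3HF in MeCN cleaves only the silyl ether and should give the hydroxy ketone (1R,3S,4S,6R)-4-(3,3-diethoxyprop-1-en-2-yl)-3-hydroxy-1-methyl-6-(trimethylsilyl)-7-oxabicyclo[4.1.0]heptan-2-one F5. Acylation as in step 9 gives the ester (1R,3S,4S,6R)-4-(3,3-diethoxyprop-1-en-2-yl)-1-methyl-2-oxo-6-(trimethylsilyl)-7-oxabicyclo[4.1.0]heptan-3-yl (2E)-2-methylbut-2-enoate F6. Fluoride protodesilylation of the epoxysilane in F6 (CsF in wet DMSO, or TBAF/AcOH) then comes back to the route at 14.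

Step 14. What may go wrong: loss of regioselectivity in the hydrogen abstraction (a methyl hydrogen instead of the CH2 between ketone and alkene, which gives a secondary allylic hydroperoxide), or migration of the prenyl double bond of 19 into conjugation before the oxidation, which shuts the ene pathway down. Fallback: the pericyclic singlet-oxygen reaction is replaced by a radical-chain autoxidation with ground-state oxygen, a known route from β,γ-unsaturated ketones to γ-hydroperoxy enones. The fallback sets out from 19 and uses O2 with catalytic N-hydroxyphthalimide in MeCN at 30–40 °C in the dark. The N-oxyl radical removes the weakest hydrogen, that of the doubly activated CH2 (the conjugated isomer gives the same delocalised radical from its tertiary γ-hydrogen). Oxygen adds at the tertiary terminus so that enone conjugation is gained, and chain transfer comes back to the route at 20 without any new compound.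

**Further compounds**

F1 | step 4 | rac-5-(3,3-diethoxyprop-1-en-2-yl)-2-methyl-3-(trimethylsilyl)cyclohex-2-en-1-one | C=C(C(OCC)OCC)C1CC([Si](C)(C)C)=C(C)C(=O)C1
F2 | step 4 | lithium (6R)-6-(3,3-diethoxyprop-1-en-2-yl)-3-methyl-4-(trimethylsilyl)cyclohexa-1,3-dien-2-olate | C=C(C(OCC)OCC)[C@@H]1CC([Si](C)(C)C)=C(C)C(O[Li])=C1
F3 | step 4 | triethyl{[(6R)-6-(3,3-diethoxyprop-1-en-2-yl)-3-methyl-4-(trimethylsilyl)cyclohexa-1,3-dien-2-yl]oxy}silane | C=C(C(OCC)OCC)[C@@H]1CC([Si](C)(C)C)=C(C)C(O[Si](CC)(CC)CC)=C1
F4 | step 4 | 5-(3,3-diethoxyprop-1-en-2-yl)-2-methyl-1-[(triethylsilyl)oxy]-3-(trimethylsilyl)-7-oxabicyclo[4.1.0]hept-2-ene (oxirane oxygen trans to the side chain) | C=C(C(OCC)OCC)[C@@H]1CC([Si](C)(C)C)=C(C)[C@@]2(O[Si](CC)(CC)CC)O[C@@H]12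
F5 | step 8 | (1R,3S,4S,6R)-4-(3,3-diethoxyprop-1-en-2-yl)-3-hydroxy-1-methyl-6-(trimethylsilyl)-7-oxabicyclo[4.1.0]heptan-2-one | C=C(C(OCC)OCC)[C@@H]1C[C@]2([Si](C)(C)C)O[C@]2(C)C(=O)[C@H]1O
F6 | step 8 | (1R,3S,4S,6R)-4-(3,3-diethoxyprop-1-en-2-yl)-1-methyl-2-oxo-6-(trimethylsilyl)-7-oxabicyclo[4.1.0]heptan-3-yl (2E)-2-methylbut-2-enoate | C=C(C(OCC)OCC)[C@@H]1C[C@]2([Si](C)(C)C)O[C@]2(C)C(=O)[C@H]1OC(=O)/C(C)=C/C
F0 | step 14 | none | none
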